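**Retrosynthetic overview**
1. Target ⇐ C12 silyl ether ⇐ C8 carbinol (MnO2) ⇐ ring diyne, whose cis-semihydrogenation gives both Z ring alkenes (C2=C3, C6=C7).
2. The only ring (11-membered carbocycle) is closed late, at C8–C9, by a CrCl2/NiCl2 coupling of a C9 vinyl iodide with a C8 ynal.
3. C3–C4: acetylide acylation by an α-hydroxy ester, then catalyst-controlled ynone reduction (sets C4); the senecioate is put on before ring closure.
4. Key bond C5–C6: 3,3-diethoxypropyne, a β-formylvinyl anion (d3, homoenolate-type) equivalent, adds enantioselectively to the ketone carbon of ethyl pyruvate; both carbons are electrophilic in the unmasked C5(OH)–C6=C7–C8=O array. This sets C5.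
5. C1: enantioselective SN2′ alkynylation of geranyl phosphate; C9/C12: α-iodo Wittig olefination of the C10 aldehyde.

Assumption: the target is handled as the open γ-hydroxy dienone drawn; labels used below are ring carbons C1 (quaternary) → C2=C3 → C4 (ester carbinol) → C5 (tertiary carbinol) → C6=C7 → C8 (ketone) → C9=C10 → C11, with C12 the hydroxymethyl carbon (target = 1S,4S,5S; 2Z,6Z,9Z).

**Route**

Step 1
Reactants: 1 geraniol; 2 diethyl chlorophosphate
Product: 3 geranyl diethyl phosphate
Conditions: Et3N, DMAP (10 mol %), CH2Cl2, 0 → 25 °C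
Reagents that add atoms: diethyl chlorophosphate (2), CCOP(=O)(Cl)OCC
Why: O-phosphorylation of the primary allylic alcohol installs the leaving group for allylic substitution and leaves the E-trisubstituted alkene untouched.

Step 2
Reactants: 3 geranyl diethyl phosphate; 4 (trimethylsilyl)acetylene
Product: 6 [(3S)-3-ethenyl-3,7-dimethyloct-6-en-1-yn-1-yl]trimethylsilane, via alkynylalane 5 (not isolated)
Conditions: 4, i-Bu2AlH, Et3N (5 mol %), hexanes, 22 °C; then 3, CuCl2·2H2O (5 mol %), chiral sulfonate-bearing imidazolinium salt (NHC precursor, 5 mol %, antipode giving S), THF, −30 °C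
Reagents that add atoms: (trimethylsilyl)acetylene (4), C#C[Si](C)(C)C
Why: The chiral NHC complex formed from CuCl2·2H2O delivers the alkynyl group of the alane to the γ-carbon (enantioselective SN2′ allylic substitution), creating the C1 quaternary centre (S) on one face of the E-alkene, the fixed alkene geometry differentiating methyl from the 4-methylpent-3-enyl group.

Step 3
Reactants: 6 [(3S)-3-ethenyl-3,7-dimethyloct-6-en-1-yn-1-yl]trimethylsilane
Product: 10 (3S)-3-ethynyl-3,7-dimethyloct-6-en-1-ol, via alkylborane 8 (not isolated), via silyl alkynol 9 (not isolated)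
Conditions: 9-BBN (1.1 equiv), THF, 0 → 25 °C; then NaOH (aq), 7, MeOH, 0 → 25 °C
Reagents that add atoms: hydrogen peroxide (7), OO
Why: 9-BBN hydroborates only the monosubstituted vinyl group anti-Markovnikov (hydroboration–oxidation) and the methanolic hydroxide of the oxidative work-up also cleaves the alkynyl–silicon bond, C1 being untouched.

Step 4
Reactants: 10 (3S)-3-ethynyl-3,7-dimethyloct-6-en-1-ol
Product: 11 (3S)-3-ethynyl-3,7-dimethyloct-6-enal
Conditions: Dess–Martin periodinane, CH2Cl2, 0 → 25 °C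
Reagents that add atoms: none
Why: Dess–Martin oxidation gives the C10 aldehyde without over-oxidation and there is no α-stereocentre to epimerise.

Step 5
Reactants: 11 (3S)-3-ethynyl-3,7-dimethyloct-6-enal; 12 ethyl (triphenylphosphoranylidene)acetate; 13 N-iodosuccinimide
Product: 15 ethyl (2Z,5S)-5-ethynyl-2-iodo-5,9-dimethyldeca-2,8-dienoate, via iodo ylide 14 (not isolated)
Conditions: 12, 13, CH2Cl2, −20 °C; then 11, 25 °C
Reagents that add atoms: ethyl (triphenylphosphoranylidene)acetate (12), CCOC(=O)C=P(c1ccccc1)(c1ccccc1)c1ccccc1; N-iodosuccinimide (13), O=C1CCC(=O)N1I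
Why: Wittig olefination with the stabilised α-iodo ylide (made in the flask by iodination of the ylide) puts the ester trans to the chain, so iodine ends up cis to C11 (Z), which fixes the C9=C10 geometry of the target.

Step 6
Reactants: 15 ethyl (2Z,5S)-5-ethynyl-2-iodo-5,9-dimethyldeca-2,8-dienoate
Product: 16 (2Z,5S)-5-ethynyl-2-iodo-5,9-dimethyldeca-2,8-dien-1-ol
Conditions: i-Bu2AlH (2.5 equiv), CH2Cl2, −78 °C
Reagents that add atoms: none
Why: 1,2-Reduction of the enoate by the aluminium hydride gives the allylic alcohol (C12) and leaves the vinyl iodide and the alkyne intact at low temperature.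

Step 7
Reactants: 16 (2Z,5S)-5-ethynyl-2-iodo-5,9-dimethyldeca-2,8-dien-1-ol; 17 tert-butyl(chloro)diphenylsilane
Product: 18 tert-butyl{[(2Z,5S)-5-ethynyl-2-iodo-5,9-dimethyldeca-2,8-dien-1-yl]oxy}diphenylsilane
Conditions: imidazole, CH2Cl2, 25 °C
Reagents that add atoms: tert-butyl(chloro)diphenylsilane (17), CC(C)(C)[Si](Cl)(c1ccccc1)c1ccccc1
Why: Silyl ether protection of the primary alcohol with an acid-stable group that survives the later acetal hydrolysis and keeps C12 from being oxidised in step 15.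

Step 8 (key step)
Reactants: 19 ethyl pyruvate; 20 3,3-diethoxyprop-1-yne
Product: 21 ethyl (2S)-5,5-diethoxy-2-hydroxy-2-methylpent-3-ynoate
Conditions: Zn(OTf)2 (20 mol %), 2-(dimethylamino)-1-(4-nitrophenyl)-3-(tert-butyldimethylsilyloxy)propan-1-ol (22 mol %, antipode giving S), Et3N (30 mol %), toluene, 60 °C
Reagents that add atoms: 3,3-diethoxyprop-1-yne (20), C#CC(OCC)OCC
Why: The zinc acetylide of the propiolaldehyde acetal, a β-formylvinyl anion (d3, homoenolate-type) equivalent, adds to the pyruvate ketone (catalytic enantioselective alkynylation of an α-keto ester), joining the future β-carbon of the C8 enone (C6) to the carbonyl carbon C5, with the chiral zinc amino-alkoxide choosing the ketone face and so setting C5 (S).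

Step 9
Reactants: 18 tert-butyl{[(2Z,5S)-5-ethynyl-2-iodo-5,9-dimethyldeca-2,8-dien-1-yl]oxy}diphenylsilane; 21 ethyl (2S)-5,5-diethoxy-2-hydroxy-2-methylpent-3-ynoate
Product: 24 seco ynone (C4 ketone), via lithium acetylide 22 (not isolated), via lithium alkoxide 23 (not isolated)
Conditions: LiN(i-Pr)2 (2.1 equiv), THF, −78 → −20 °C; then H2O
Reagents that add atoms: ethyl (2S)-5,5-diethoxy-2-hydroxy-2-methylpent-3-ynoate (21), CCOC(=O)[C@@](C)(O)C#CC(OCC)OCC
Why: Acylation of the lithium acetylide by the ester (nucleophilic acyl substitution) stops at the ynone because the chelated dilithio tetrahedral intermediate collapses only on work-up and 21 has no enolisable hydrogen, the amide base leaving the vinyl iodide alone at low temperature.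

Step 10
Reactants: 24 seco ynone (C4 ketone)
Product: 25 seco diol (4S,5S)
Conditions: RuCl[(R,R)-TsDPEN](p-cymene) (3 mol %), KOH (3 mol %), i-PrOH, 25 °C
Reagents that add atoms: none
Why: Noyori asymmetric transfer hydrogenation of the ynone is catalyst-controlled (the alkyne takes the π-site of RuCl[(R,R)-TsDPEN](p-cymene)), giving the 4S propargylic alcohol, syn to the C5 hydroxyl.

Step 11
Reactants: 25 seco diol (4S,5S); 26 3-methylbut-2-enoyl chloride
Product: 27 seco senecioate
Conditions: pyridine, DMAP (10 mol %), CH2Cl2, 0 °C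
Reagents that add atoms: 3-methylbut-2-enoyl chloride (26), CC(C)=CC(=O)Cl
Why: DMAP-catalysed esterification acylates the secondary propargylic alcohol selectively over the hindered tertiary C5 alcohol.

Step 12
Reactants: 27 seco senecioate; 28 water
Product: 29 seco ynal
Conditions: HCO2H/H2O (9:1), CH2Cl2, 0 °C
Reagents that add atoms: water (28), O
Why: Acid-catalysed acetal hydrolysis unmasks the C8 aldehyde, the linear alkyne preventing lactol formation with the C5 hydroxyl, while the silyl ether and ester survive.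

Step 13
Reactants: 29 seco ynal
Product: 30 macrocyclic diynol (C8 epimers)
Conditions: CrCl2 (8 equiv), NiCl2 (2 mol %), THF/DMF (3:1), 25 °C, 2 mM, slow addition
Reagents that add atoms: none
Why: Nozaki–Hiyama–Kishi reaction, in which the vinyl iodide is turned by NiCl2/CrCl2 into a vinyl organochromium that adds 1,2 to the ynal with retention of the C9=C10 geometry, closes the 11-membered ring and tolerates the free tertiary alcohol and the ester (the C8 configuration is irrelevant).

Step 14
Reactants: 30 macrocyclic diynol (C8 epimers)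
Product: 31 macrocyclic (2Z,6Z,9Z)-trienol (C8 epimers)
Conditions: H2 (1 atm), Pd/CaCO3 poisoned with Pb(OAc)2, quinoline, EtOAc, 25 °C, stopped after 2 equiv H2
Reagents that add atoms: none
Why: Lindlar semihydrogenation (syn addition of H2) converts both ring alkynes into the 2Z and 6Z alkenes, while the trisubstituted and conjugated alkenes are not reduced.

Step 15
Reactants: 31 macrocyclic (2Z,6Z,9Z)-trienol (C8 epimers)
Product: 32 dienone silyl ether
Conditions: MnO2 (20 equiv), CH2Cl2, 25 °C
Reagents that add atoms: none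
Why: MnO2 oxidation of the doubly allylic secondary alcohol gives the cross-conjugated dienone, the tertiary alcohol, ester and silyl ether being inert and both C8 epimers converging.

Step 16
Reactants: 32 dienone silyl ether
Product: 33 target (CNP0230506.5)
Conditions: HF·pyridine, pyridine/THF, 0 → 25 °C
Reagents that add atoms: none
Why: Buffered fluoride desilylation frees the primary allylic alcohol without acyl migration or base-induced isomerisation of the Z-enone.

**Compound list**

1 | geraniol, (2E)-3,7-dimethylocta-2,6-dien-1-ol | CC(C)=CCC/C(C)=C/CO | starting material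
2 | diethyl chlorophosphate | CCOP(=O)(Cl)OCC | starting material
3 | geranyl diethyl phosphate | CC(C)=CCC/C(C)=C/COP(=O)(OCC)OCC | intermediate
4 | (trimethylsilyl)acetylene | C#C[Si](C)(C)C | starting material
5 | diisobutyl[(trimethylsilyl)ethynyl]alane | CC(C)C[Al](CC(C)C)C#C[Si](C)(C)C | intermediate (not isolated)
6 | [(3S)-3-ethenyl-3,7-dimethyloct-6-en-1-yn-1-yl]trimethylsilane | CC(C)=CCC[C@](C=C)(C)C#C[Si](C)(C)C | intermediate
7 | hydrogen peroxide | OO | starting material
8 | B-alkyl-9-borabicyclo[3.3.1]nonane adduct of 6 (boron on the terminal vinyl carbon, C1 unchanged) | CC(C)=CCC[C@](CCB1C2CCCC1CCC2)(C)C#C[Si](C)(C)C | intermediate (not isolated)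
9 | (3S)-3,7-dimethyl-3-[(trimethylsilyl)ethynyl]oct-6-en-1-ol | CC(C)=CCC[C@](CCO)(C)C#C[Si](C)(C)C | intermediate (not isolated)
10 | (3S)-3-ethynyl-3,7-dimethyloct-6-en-1-ol | CC(C)=CCC[C@](CCO)(C)C#C | intermediate
11 | (3S)-3-ethynyl-3,7-dimethyloct-6-enal | CC(C)=CCC[C@](CC=O)(C)C#C | intermediate
12 | ethyl (triphenylphosphoranylidene)acetate | CCOC(=O)C=P(c1ccccc1)(c1ccccc1)c1ccccc1 | starting material
13 | N-iodosuccinimide | O=C1CCC(=O)N1I | starting material
14 | ethyl iodo(triphenylphosphoranylidene)acetate | IC(C(=O)OCC)=P(c1ccccc1)(c1ccccc1)c1ccccc1 | intermediate (not isolated)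
15 | ethyl (2Z,5S)-5-ethynyl-2-iodo-5,9-dimethyldeca-2,8-dienoate | I/C(C(=O)OCC)=C\C[C@](C)(CCC=C(C)C)C#C | intermediate
16 | (2Z,5S)-5-ethynyl-2-iodo-5,9-dimethyldeca-2,8-dien-1-ol | I/C(CO)=C\C[C@](C)(CCC=C(C)C)C#C | intermediate
17 | tert-butyl(chloro)diphenylsilane | CC(C)(C)[Si](Cl)(c1ccccc1)c1ccccc1 | starting material
18 | tert-butyl{[(2Z,5S)-5-ethynyl-2-iodo-5,9-dimethyldeca-2,8-dien-1-yl]oxy}diphenylsilane | I/C(CO[Si](C(C)(C)C)(c1ccccc1)c1ccccc1)=C\C[C@](C)(CCC=C(C)C)C#C | intermediate
19 | ethyl pyruvate | CCOC(=O)C(C)=O | starting material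
20 | 3,3-diethoxyprop-1-yne | C#CC(OCC)OCC | starting material
21 | ethyl (2S)-5,5-diethoxy-2-hydroxy-2-methylpent-3-ynoate | CCOC(=O)[C@@](C)(O)C#CC(OCC)OCC | intermediate
22 | lithium acetylide of 18 | I/C(CO[Si](C(C)(C)C)(c1ccccc1)c1ccccc1)=C\C[C@](C)(CCC=C(C)C)C#C[Li] | intermediate (not isolated)
23 | lithium alkoxide of 21 | CCOC(=O)[C@@](C)(O[Li])C#CC(OCC)OCC | intermediate (not isolated)
24 | seco ynone: C12 silyl ether, 9Z iodo-C9=C10, C11H2, (1S)-C1 (methyl, 4-methylpent-3-enyl), C2≡C3, C4 ketone, (5S)-C5 (methyl, OH), C6≡C7, C8 diethyl acetal | I/C(CO[Si](C(C)(C)C)(c1ccccc1)c1ccccc1)=C\C[C@](C)(CCC=C(C)C)C#CC(=O)[C@@](C)(O)C#CC(OCC)OCC | intermediate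
25 | seco diol: as 24 with (4S)-C4H(OH) | I/C(CO[Si](C(C)(C)C)(c1ccccc1)c1ccccc1)=C\C[C@](C)(CCC=C(C)C)C#C[C@H](O)[C@@](C)(O)C#CC(OCC)OCC | intermediate
26 | 3-methylbut-2-enoyl chloride | CC(C)=CC(=O)Cl | starting material
27 | seco senecioate: as 25 with the C4 oxygen acylated by 3-methylbut-2-enoyl | I/C(CO[Si](C(C)(C)C)(c1ccccc1)c1ccccc1)=C\C[C@](C)(CCC=C(C)C)C#C[C@H](OC(=O)C=C(C)C)[C@@](C)(O)C#CC(OCC)OCC | intermediate
28 | water | O | starting material
29 | seco ynal: as 27 with C8 as free aldehyde | I/C(CO[Si](C(C)(C)C)(c1ccccc1)c1ccccc1)=C\C[C@](C)(CCC=C(C)C)C#C[C@H](OC(=O)C=C(C)C)[C@@](C)(O)C#CC=O | intermediate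
30 | macrocyclic diynol: 11-membered ring, C2≡C3, C6≡C7, C8H(OH) (both epimers), 9Z, C12 silyl ether, 1S,4S,5S | CC(C)=CCC[C@]1(C)C#C[C@H](OC(=O)C=C(C)C)[C@@](C)(O)C#CC(O)/C(CO[Si](C(C)(C)C)(c2ccccc2)c2ccccc2)=C\C1 | intermediate
31 | macrocyclic (2Z,6Z,9Z)-trienol, C8H(OH) (both epimers), C12 silyl ether | CC(C)=CCC[C@]1(C)/C=C\[C@H](OC(=O)C=C(C)C)[C@@](C)(O)/C=C\C(O)/C(CO[Si](C(C)(C)C)(c2ccccc2)c2ccccc2)=C\C1 | intermediate
32 | dienone silyl ether (12-O-tert-butyldiphenylsilyl ether of the target) | CC(C)=CCC[C@]1(C)/C=C\[C@H](OC(=O)C=C(C)C)[C@@](C)(O)/C=C\C(=O)/C(CO[Si](C(C)(C)C)(c2ccccc2)c2ccccc2)=C\C1 | intermediate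
33 | CNP0230506.5 (1S,4S,5S; 2Z,6Z,9Z) | CC(C)=CCC[C@]1(C)/C=C\[C@H](OC(=O)C=C(C)C)[C@@](C)(O)/C=C\C(=O)/C(CO)=C\C1 | target

**Totals**
Total step count: 16. Longest linear sequence: 15 steps (steps 1–7 and 9–16, from geraniol); step 8 is a one-step side branch.

**Three steps most likely to fail, with fallbacks**

Step 2 (enantioselectivity at C1, where methyl and a primary alkyl chain must be told apart, and SN2′ selectivity with the silylalkynyl alane). The fallback sets out from 3 and comes back at 6; it makes the C1–B bond first and the C1–C2 bond stereospecifically afterwards. Enantioselective allylic borylation of 3 (B2(pin)2, CuCl, chiral NHC, NaOMe, THF) gives 2-[(3R)-3,7-dimethylocta-1,6-dien-3-yl]-4,4,5,5-tetramethyl-1,3,2-dioxaborolane F1. Addition of α-lithiated vinyl N,N-diisopropylcarbamate and I2/NaOMe-induced 1,2-migration (Zweifel-type, retention at the migrating carbon) gives (3S)-3-ethenyl-3,7-dimethylocta-1,6-dien-2-yl N,N-diisopropylcarbamate F2. Elimination with LiN(i-Pr)2 gives (3S)-3-ethenyl-3,7-dimethyloct-6-en-1-yne F3, and n-BuLi/Me3SiCl returns 6.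

Step 8 (the key C5–C6 bond: pyruvate is enolisable and can self-condense, and the ee of this ketone alkynylation is untested). The fallback sets out from 18 and comes back at 25, which also bypasses step 9; the same three-carbon reversed-polarity unit is added last, under substrate control. Compound 18 is deprotonated with LiN(i-Pr)2 and acylated with ethyl 2,2-diethoxypropanoate to give the ynone ketal F4. RuCl[(R,R)-TsDPEN](p-cymene)/i-PrOH reduces it to the (4S)-propargylic alcohol F5, and dilute aqueous acid unmasks the α-hydroxy methyl ketone F6. BrMgC≡CCH(OEt)2 (3 equiv, THF, −78 °C) then adds through the five-membered magnesium chelate of the C4 alkoxide and the C5 ketone, from the side of the C4 hydrogen (Cram chelate model), which gives the 4S,5S syn diol 25.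

Step 13 (closure of an 11-membered ring that holds two alkynes and a Z-alkene, starting from a sensitive ynal). The fallback sets out from 27 and comes back at 31; the chain is made cis and flexible before it is cyclised. Both alkynes of 27 are cis-reduced with zinc activated by Cu(OAc)2 and AgNO3 in MeOH/H2O, which spares the vinyl iodide, to give the (2Z,6Z)-diene acetal F7. Acetal hydrolysis gives the (6Z)-enal F8, in equilibrium with its five-membered lactol. CrCl2/NiCl2 ring closure of F8 under high dilution gives 31 directly.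

**Further compounds**
F1 | step 2 | 2-[(3R)-3,7-dimethylocta-1,6-dien-3-yl]-4,4,5,5-tetramethyl-1,3,2-dioxaborolane | CC(C)=CCC[C@](C=C)(C)B1OC(C)(C)C(C)(C)O1
F2 | step 2 | (3S)-3-ethenyl-3,7-dimethylocta-1,6-dien-2-yl N,N-diisopropylcarbamate | CC(C)=CCC[C@](C=C)(C)C(=C)OC(=O)N(C(C)C)C(C)C
F3 | step 2 | (3S)-3-ethenyl-3,7-dimethyloct-6-en-1-yne | CC(C)=CCC[C@](C=C)(C)C#C
F4 | step 8 | ynone ketal: 18 acylated at the alkyne terminus by 2,2-diethoxypropanoyl (C4 ketone, C5 diethyl ketal) | I/C(CO[Si](C(C)(C)C)(c1ccccc1)c1ccccc1)=C\C[C@](C)(CCC=C(C)C)C#CC(=O)C(C)(OCC)OCC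
F5 | step 8 | (4S)-propargylic alcohol ketal | I/C(CO[Si](C(C)(C)C)(c1ccccc1)c1ccccc1)=C\C[C@](C)(CCC=C(C)C)C#C[C@H](O)C(C)(OCC)OCC
F6 | step 8 | (4S)-α-hydroxy methyl ketone | I/C(CO[Si](C(C)(C)C)(c1ccccc1)c1ccccc1)=C\C[C@](C)(CCC=C(C)C)C#C[C@H](O)C(C)=O
F7 | step 13 | (2Z,6Z)-diene acetal (both alkynes of 27 cis-reduced) | I/C(CO[Si](C(C)(C)C)(c1ccccc1)c1ccccc1)=C\C[C@](C)(CCC=C(C)C)/C=C\[C@H](OC(=O)C=C(C)C)[C@@](C)(O)/C=C\C(OCC)OCC
F8 | step 13 | (2Z,6Z)-dienal (open form of the lactol) | I/C(CO[Si](C(C)(C)C)(c1ccccc1)c1ccccc1)=C\C[C@](C)(CCC=C(C)C)/C=C\[C@H](OC(=O)C=C(C)C)[C@@](C)(O)/C=C\C=O
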